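**Retrosynthetic overview**
- The target is unmasked last by fluoride cleavage of seven aryl silyl ethers from a fully silylated cis-flavan-3-yl caffeate.
- Ring C, both stereocentres and the position of the ester come from one [4+2] addition of an A-ring ortho-quinone methide (phloroglucinol unit plus one CH2) to a (Z)-enol caffeate.
- The quinone methide is released from a 1,3,2-dioxaborin closed in the same flask, so the temporary dioxaborin ring and then the pyran ring C are formed in one operation.
- The (Z)-enol ester comes from anti-Markovnikov, trans addition of silylated caffeic acid to the B-ring arylalkyne (made from 3,4,5-trihydroxybenzaldehyde).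
- Ring order: the A, B and caffeoyl arenes are bought; the dioxaborin is formed first (temporary), ring C last.

Assumption: the sense of induction of the chiral acid in step 6 cannot be predicted; the catalyst enantiomer that leads to the (2R,3R) adduct is assigned from the first run.

**Step 1**
Reactants: 1 caffeic acid
Product: 3 (E)-3-[3,4-bis(tert-butyldimethylsilyloxy)phenyl]prop-2-enoic acid, via silyl ester 2 (not isolated)
Conditions: TBSCl (3.5 equiv), imidazole, DMF, rt; then AcOH/THF/H2O, rt
Reagents that add atoms: tert-butyldimethylsilyl chloride, CC(C)(C)[Si](C)(C)Cl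
Why: Imidazole-promoted silylation caps both phenols and the acid, and only the much more labile silyl ester is hydrolysed by dilute aqueous acetic acid, leaving the aryl silyl ethers and the E alkene intact (silyl ether protection, selective silyl ester hydrolysis).

**Step 2**
Reactants: 4 3,4,5-trihydroxybenzaldehyde
Product: 5 3,4,5-tris(tert-butyldimethylsilyloxy)benzaldehyde
Conditions: TBSCl (3.6 equiv), imidazole, DMF, rt
Reagents that add atoms: tert-butyldimethylsilyl chloride, CC(C)(C)[Si](C)(C)Cl
Why: Silyl ether protection of the three phenols proceeds without touching the aldehyde and gives a non-enolisable aldehyde for the homologation.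

**Step 3**
Reactants: 5 3,4,5-tris(tert-butyldimethylsilyloxy)benzaldehyde
Product: 6 5-ethynyl-1,2,3-tris(tert-butyldimethylsilyloxy)benzene
Conditions: Me3SiCHN2, n-BuLi, THF, −78 °C to rt
Reagents that add atoms: trimethylsilyldiazomethane, C[Si](C)(C)C=[N+]=[N-]
Why: Lithiated trimethylsilyldiazomethane adds to the aldehyde, Peterson-type loss of silanolate gives a diazoalkene that loses nitrogen, and 1,2-hydride shift of the alkylidene carbene gives the terminal alkyne (Colvin rearrangement) under cold aprotic conditions that aryl silyl ethers tolerate.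

**Step 4**
Reactants: 3 (E)-3-[3,4-bis(tert-butyldimethylsilyloxy)phenyl]prop-2-enoic acid; 6 5-ethynyl-1,2,3-tris(tert-butyldimethylsilyloxy)benzene
Product: 7 (Z)-2-[3,4,5-tris(tert-butyldimethylsilyloxy)phenyl]ethenyl (E)-3-[3,4-bis(tert-butyldimethylsilyloxy)phenyl]prop-2-enoate
Conditions: Ru(η3-CH2C(CH3)CH2)2(Ph2P(CH2)4PPh2) (2 mol %), toluene, 65 °C
Reagents that add atoms: none
Why: The ruthenium catalyst converts the terminal alkyne into a vinylidene whose alpha carbon is attacked by the carboxylate, so the acid adds anti-Markovnikov and trans to give the (Z)-enol ester (ruthenium-catalysed hydro-oxycarbonylation of alkynes), fixing the alkene geometry that later becomes the 2,3-cis relationship.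

**Step 5**
Reactants: 8 phloroglucinol
Product: 9 3,5-bis(tert-butyldimethylsilyloxy)phenol
Conditions: TBSCl (2.0 equiv), imidazole, DMF, 0 °C to rt; chromatography
Reagents that add atoms: tert-butyldimethylsilyl chloride, CC(C)(C)[Si](C)(C)Cl
Why: Statistical silyl ether protection of the threefold-symmetric triol gives the bis-silyl ether as the main fraction with two equivalents of chloride, and the mono- and tris-silyl ethers are separated and recycled.

**Step 6**
Reactants: 9 3,5-bis(tert-butyldimethylsilyloxy)phenol; 7 (Z)-2-[3,4,5-tris(tert-butyldimethylsilyloxy)phenyl]ethenyl (E)-3-[3,4-bis(tert-butyldimethylsilyloxy)phenyl]prop-2-enoate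
Product: 12 (2R,3R)-5,7-bis(tert-butyldimethylsilyloxy)-2-[3,4,5-tris(tert-butyldimethylsilyloxy)phenyl]-3,4-dihydro-2H-chromen-3-yl (E)-3-[3,4-bis(tert-butyldimethylsilyloxy)phenyl]prop-2-enoate, via dioxaborin 10 (not isolated), via quinone methide 11 (not isolated)
Conditions: (CH2O)n, PhB(OH)2, EtCO2H (cat.), toluene, reflux, Dean–Stark; evaporate; then 7 (0.7 equiv), 3,3'-bis(2,4,6-triisopropylphenyl)-1,1'-binaphthalene-2,2'-diyl N-(trifluoromethylsulfonyl)phosphoramide (10 mol %, the enantiomer that furnishes the (2R,3R) adduct), 4 Å MS, CH2Cl2, −40 to 0 °C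
Reagents that add atoms: formaldehyde (used as paraformaldehyde), C=O
Why: Proposed new method: boron-templated ortho-hydroxymethylation (Nagata reaction) first closes the 1,3,2-dioxaborin 10, the chiral N-triflylphosphoramide then ionises its benzylic C–O bond to the ion-paired ortho-quinone methide 11, and this heterodiene adds to the (Z)-enol ester in an inverse-electron-demand oxa-Diels–Alder reaction that closes the pyran ring, the methide CH2 bonding to the acyloxy-bearing carbon because the positive charge developing at the other carbon is stabilised by the aryl group and by the neighbouring ester carbonyl (the acid-bound acyloxy oxygen being a poor donor), so that suprafacial addition to the Z alkene fixes the 2,3-cis relationship and the chiral counter-anion selects the alkene face that gives (2R,3R); the closest known reactions are chiral N-triflylphosphoramide-catalysed [4+2] cycloadditions of in situ ortho-quinone methides with styrenes and Lewis-acid-promoted cycloadditions of 2-phenyl-4H-1,3,2-benzodioxaborins with alkenes.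

**Step 7**
Reactants: 12 (2R,3R)-5,7-bis(tert-butyldimethylsilyloxy)-2-[3,4,5-tris(tert-butyldimethylsilyloxy)phenyl]-3,4-dihydro-2H-chromen-3-yl (E)-3-[3,4-bis(tert-butyldimethylsilyloxy)phenyl]prop-2-enoate
Product: 13 epigallocatechin 3-O-caffeate, (2R,3R)-5,7-dihydroxy-2-(3,4,5-trihydroxyphenyl)-3,4-dihydro-2H-chromen-3-yl (E)-3-(3,4-dihydroxyphenyl)prop-2-enoate
Conditions: HF·pyridine, pyridine, THF, 0 °C to rt, argon
Reagents that add atoms: none
Why: Buffered hydrogen fluoride cleaves all seven aryl Si–O bonds (fluoride-mediated desilylation) under mildly acidic conditions that neither hydrolyse the ester nor open the pyran ring, so C2 and C3 keep the (2R,3R) configuration and the caffeoyl alkene stays E.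

**Compound list**
1 | caffeic acid | O=C(O)/C=C/c1ccc(O)c(O)c1 | starting material
2 | tert-butyldimethylsilyl (E)-3-[3,4-bis(tert-butyldimethylsilyloxy)phenyl]prop-2-enoate | CC(C)(C)[Si](C)(C)OC(=O)/C=C/c1ccc(O[Si](C)(C)C(C)(C)C)c(O[Si](C)(C)C(C)(C)C)c1 | intermediate
3 | (E)-3-[3,4-bis(tert-butyldimethylsilyloxy)phenyl]prop-2-enoic acid | O=C(O)/C=C/c1ccc(O[Si](C)(C)C(C)(C)C)c(O[Si](C)(C)C(C)(C)C)c1 | intermediate
4 | 3,4,5-trihydroxybenzaldehyde | O=Cc1cc(O)c(O)c(O)c1 | starting material
5 | 3,4,5-tris(tert-butyldimethylsilyloxy)benzaldehyde | O=Cc1cc(O[Si](C)(C)C(C)(C)C)c(O[Si](C)(C)C(C)(C)C)c(O[Si](C)(C)C(C)(C)C)c1 | intermediate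
6 | 5-ethynyl-1,2,3-tris(tert-butyldimethylsilyloxy)benzene | C#Cc1cc(O[Si](C)(C)C(C)(C)C)c(O[Si](C)(C)C(C)(C)C)c(O[Si](C)(C)C(C)(C)C)c1 | intermediate
7 | (Z)-2-[3,4,5-tris(tert-butyldimethylsilyloxy)phenyl]ethenyl (E)-3-[3,4-bis(tert-butyldimethylsilyloxy)phenyl]prop-2-enoate | O=C(/C=C/c1ccc(O[Si](C)(C)C(C)(C)C)c(O[Si](C)(C)C(C)(C)C)c1)O/C=C\c1cc(O[Si](C)(C)C(C)(C)C)c(O[Si](C)(C)C(C)(C)C)c(O[Si](C)(C)C(C)(C)C)c1 | intermediate
8 | phloroglucinol | Oc1cc(O)cc(O)c1 | starting material
9 | 3,5-bis(tert-butyldimethylsilyloxy)phenol | Oc1cc(O[Si](C)(C)C(C)(C)C)cc(O[Si](C)(C)C(C)(C)C)c1 | intermediate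
10 | 5,7-bis(tert-butyldimethylsilyloxy)-2-phenyl-4H-1,3,2-benzodioxaborinine (dioxaborin) | CC(C)(C)[Si](C)(C)Oc1cc(O[Si](C)(C)C(C)(C)C)c2COB(c3ccccc3)Oc2c1 | intermediate
11 | 3,5-bis(tert-butyldimethylsilyloxy)-6-methylidenecyclohexa-2,4-dien-1-one (quinone methide) | C=C1C(=O)C=C(O[Si](C)(C)C(C)(C)C)C=C1O[Si](C)(C)C(C)(C)C | intermediate
12 | (2R,3R)-5,7-bis(tert-butyldimethylsilyloxy)-2-[3,4,5-tris(tert-butyldimethylsilyloxy)phenyl]-3,4-dihydro-2H-chromen-3-yl (E)-3-[3,4-bis(tert-butyldimethylsilyloxy)phenyl]prop-2-enoate | O=C(/C=C/c1ccc(O[Si](C)(C)C(C)(C)C)c(O[Si](C)(C)C(C)(C)C)c1)O[C@@H]1Cc2c(O[Si](C)(C)C(C)(C)C)cc(O[Si](C)(C)C(C)(C)C)cc2O[C@@H]1c1cc(O[Si](C)(C)C(C)(C)C)c(O[Si](C)(C)C(C)(C)C)c(O[Si](C)(C)C(C)(C)C)c1 | intermediate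
13 | epigallocatechin 3-O-caffeate, (2R,3R), cis | O=C(/C=C/c1ccc(O)c(O)c1)O[C@@H]1Cc2c(O)cc(O)cc2O[C@@H]1c1cc(O)c(O)c(O)c1 | target

**Totals**
Total step count: 7. Longest linear sequence: 5 steps (steps 2, 3, 4, 6, 7).

**Steps most likely to fail, with fallbacks**

Step 6 is the riskiest. The enol ester is a weak 2π partner whose polarity is ambiguous: the regiochemistry depends on aryl and carbonyl stabilisation at C2 outweighing the donor effect of the acyloxy oxygen, and the 3,4,5-trisilyloxyphenyl group is only a modest donor. The enantio-induction is untested. The fallback sets out from 6, 3 and 9 and comes back at 12. Gold-catalysed oxidation of alkyne 6 with 8-methylquinoline N-oxide in the presence of acid 3 (Ph3PAuN(SO2CF3)2, 1,2-dichloroethane, rt) gives the phenacyl ester 2-oxo-2-[3,4,5-tris(tert-butyldimethylsilyloxy)phenyl]ethyl (E)-3-[3,4-bis(tert-butyldimethylsilyloxy)phenyl]prop-2-enoate F1. Its nucleophilic enol carbon is unambiguously the acyloxy-bearing one. That carbon is alkylated by the quinone methide released from dioxaborin 10 (made from 9 as in step 6; CF3SO3H cat., CH2Cl2, 0 °C), and cyclodehydration gives the enol ester 5,7-bis(tert-butyldimethylsilyloxy)-2-[3,4,5-tris(tert-butyldimethylsilyloxy)phenyl]-4H-chromen-3-yl (E)-3-[3,4-bis(tert-butyldimethylsilyloxy)phenyl]prop-2-enoate F2. Asymmetric transfer hydrogenation of F2 with (R)-3,3'-bis(2,4,6-triisopropylphenyl)-1,1'-binaphthalene-2,2'-diyl hydrogen phosphate and diethyl 2,6-dimethyl-1,4-dihydropyridine-3,5-dicarboxylate (toluene, 40 °C) then gives 12. In this step C3 is protonated, the 2-aryl oxocarbenium ion pairs with the chiral phosphate while C3 equilibrates through the enol ether, and hydride is delivered to C2 anti to the acyloxy group, which gives the cis (2R,3R) product. This last step is itself a proposed extension of the known phosphoric-acid-catalysed transfer hydrogenation of 2,3-disubstituted quinolines and benzopyrylium ions.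

Step 4 may give Z/E mixtures or stall with the hindered, silyl-rich partners. The fallback sets out from 6 and comes back at 7. Rhodium-catalysed trans-hydroboration of 6 with pinacolborane ([RhCl(C8H12)]2, P(CH(CH3)2)3, Et3N, cyclohexane, rt) gives the alkenylboronate 2-[(Z)-2-[3,4,5-tris(tert-butyldimethylsilyloxy)phenyl]ethenyl]-4,4,5,5-tetramethyl-1,3,2-dioxaborolane F3. F3 is coupled with acid 3 under Cu(OAc)2, Et3N, 4 Å MS, O2, CH2Cl2 (Chan–Lam-type C–O coupling with retention of alkene geometry) to give 7.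

Step 7 may suffer from air oxidation and difficult purification of the free heptaphenol, or from partial desilylation. The fallback sets out from 12 and comes back at 13. Desilylation with Et3N·3HF in THF followed in the same flask by Ac2O and pyridine gives the heptaacetate (2R,3R)-5,7-diacetoxy-2-(3,4,5-triacetoxyphenyl)-3,4-dihydro-2H-chromen-3-yl (E)-3-(3,4-diacetoxyphenyl)prop-2-enoate F4, which is stable to air and silica and is purified there. NH4OAc in aqueous methanol at rt then removes the seven aryl acetates by transesterification without touching the alkyl caffeate and gives 13.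

**Further compounds**
F1 | step 6 | 2-oxo-2-[3,4,5-tris(tert-butyldimethylsilyloxy)phenyl]ethyl (E)-3-[3,4-bis(tert-butyldimethylsilyloxy)phenyl]prop-2-enoate | O=C(/C=C/c1ccc(O[Si](C)(C)C(C)(C)C)c(O[Si](C)(C)C(C)(C)C)c1)OCC(=O)c1cc(O[Si](C)(C)C(C)(C)C)c(O[Si](C)(C)C(C)(C)C)c(O[Si](C)(C)C(C)(C)C)c1
F2 | step 6 | 5,7-bis(tert-butyldimethylsilyloxy)-2-[3,4,5-tris(tert-butyldimethylsilyloxy)phenyl]-4H-chromen-3-yl (E)-3-[3,4-bis(tert-butyldimethylsilyloxy)phenyl]prop-2-enoate | O=C(/C=C/c1ccc(O[Si](C)(C)C(C)(C)C)c(O[Si](C)(C)C(C)(C)C)c1)OC1=C(c2cc(O[Si](C)(C)C(C)(C)C)c(O[Si](C)(C)C(C)(C)C)c(O[Si](C)(C)C(C)(C)C)c2)Oc2cc(O[Si](C)(C)C(C)(C)C)cc(O[Si](C)(C)C(C)(C)C)c2C1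
F3 | step 4 | 2-[(Z)-2-[3,4,5-tris(tert-butyldimethylsilyloxy)phenyl]ethenyl]-4,4,5,5-tetramethyl-1,3,2-dioxaborolane | CC1(C)OB(/C=C\c2cc(O[Si](C)(C)C(C)(C)C)c(O[Si](C)(C)C(C)(C)C)c(O[Si](C)(C)C(C)(C)C)c2)OC1(C)C
F4 | step 7 | (2R,3R)-5,7-diacetoxy-2-(3,4,5-triacetoxyphenyl)-3,4-dihydro-2H-chromen-3-yl (E)-3-(3,4-diacetoxyphenyl)prop-2-enoate | O=C(/C=C/c1ccc(OC(C)=O)c(OC(C)=O)c1)O[C@@H]1Cc2c(OC(C)=O)cc(OC(C)=O)cc2O[C@@H]1c1cc(OC(C)=O)c(OC(C)=O)c(OC(C)=O)c1
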